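**Retrosynthetic overview** (1H-isochromene numbering; ring A = pyran O2/C1/C8a/C4a/C4/C3, ring B = cyclohexenone C4a/C5/C6/C7/C8/C8a)
1. 24 ⇐ 23 (phenol MOM removal) ⇐ 21: the C6–C7 bond of ring B is made last, by an enantioselective intramolecular aldol of the monocyclic pyran keto aldehyde 21.
2. Enabling feature: C7 lies between the C8 ketone and the C6 carbinol (aldol relationship) and is the only α-carbon of C8, since C8a is sp2. Its single hydrogen in 21 is enolisable, so the racemic centre is erased and re-set, while the cis-tetrasubstituted C4a=C8a bond of ring A holds the C8 acyl group and the C5–C6 aldehyde arm within reach.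
3. 21 ⇐ 20 ⇐ 18 ⇐ 17: masked acetaldehyde arm by Suzuki–Miyaura coupling at C4a of the ring enol triflate of a β-diketone, itself from C-acylation of dihydropyranone 15 at C8a.
4. 15 ⇐ 9 + 11 (Claisen condensation, cyclodehydration). Acyl donor 8 ⇐ 4 + 5: the hindered aryl ester is made by carboxylate SN2 while C7 is still secondary; 4 ⇐ methyl orsellinate 1.
5. Order of ring formation: ring A (step 9), then ring B (step 14).

Key step: step 14

Remark: C7 in 6–8 and 17–21 is racemic by design, so these are racemates or stereoisomer mixtures; 17 is drawn as the diketone although an enol should dominate, and 21 is drawn as the β,γ-unsaturated aldehyde although it may equilibrate with conjugated tautomers.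

**Route**

Step 1
Reactants: 1 methyl 2,4-dihydroxy-6-methylbenzoate
Product: 2 methyl 2-hydroxy-4-(methoxymethoxy)-6-methylbenzoate
Conditions: MOMCl (1.1 equiv), i-Pr2NEt, CH2Cl2, 0 to 23 °C
Reagents that add atoms: chloromethyl methyl ether, COCCl
Why: Williamson-type O-alkylation should occur only at the 4-hydroxyl, because the 2-hydroxyl is hydrogen-bonded to the ester carbonyl and far less nucleophilic.

Step 2
Reactants: 2 methyl 2-hydroxy-4-(methoxymethoxy)-6-methylbenzoate
Product: 3 methyl 2-methoxy-4-(methoxymethoxy)-6-methylbenzoate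
Conditions: MeI, K2CO3, DMF, 50 °C
Reagents that add atoms: iodomethane, CI
Why: Williamson methylation of the remaining chelated phenol; the MOM ether and the ester are inert to carbonate.

Step 3
Reactants: 3 methyl 2-methoxy-4-(methoxymethoxy)-6-methylbenzoate
Product: 4 2-methoxy-4-(methoxymethoxy)-6-methylbenzoic acid
Conditions: KOH, DMSO/H2O (4:1), 80 °C; then 1 M HCl to pH 3, 0 °C
Reagents that add atoms: potassium hydroxide, [K+].[OH-]
Why: Saponification of the di-ortho-substituted ester needs forcing base, which the MOM aryl ether tolerates, and the brief cold acidification should leave the acetal intact.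

Step 4
Reactants: 4 2-methoxy-4-(methoxymethoxy)-6-methylbenzoic acid; 5 benzyl 2-bromopropanoate (racemic)
Product: 6 benzyl 2-{[2-methoxy-4-(methoxymethoxy)-6-methylbenzoyl]oxy}propanoate
Conditions: Cs2CO3, DMF, 23 °C
Reagents that add atoms: none
Why: SN2 alkylation of the caesium carboxylate by the α-bromo ester builds the hindered aryl ester through the unhindered oxygen instead of the shielded acyl carbon; the new secondary centre is deliberately racemic because step 14 erases it.

Step 5
Reactants: 6 benzyl 2-{[2-methoxy-4-(methoxymethoxy)-6-methylbenzoyl]oxy}propanoate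
Product: 7 2-{[2-methoxy-4-(methoxymethoxy)-6-methylbenzoyl]oxy}propanoic acid
Conditions: H2 (1 atm), 10% Pd/C, EtOAc, 23 °C
Reagents that add atoms: none
Why: Hydrogenolysis of the benzyl ester, with no other reducible group present at this stage.

Step 6
Reactants: 7 2-{[2-methoxy-4-(methoxymethoxy)-6-methylbenzoyl]oxy}propanoic acid
Product: 8 1-(1H-benzotriazol-1-yl)-1-oxopropan-2-yl 2-methoxy-4-(methoxymethoxy)-6-methylbenzoate
Conditions: 1-(methylsulfonyl)-1H-benzotriazole, Et3N, THF, 65 °C
Reagents that add atoms: 1-(methylsulfonyl)-1H-benzotriazole, CS(=O)(=O)n1nnc2ccccc12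
Why: Carboxyl activation as the N-acylbenzotriazole through the mixed carboxylic–sulfonic anhydride runs under non-acidic conditions that spare the MOM ether and gives a storable C-acylating agent.

Step 7
Reactants: 9 4-hydroxybutan-2-one
Product: 10 4-[(tert-butyldimethylsilyl)oxy]butan-2-one
Conditions: TBSCl, imidazole, CH2Cl2, 0 to 23 °C
Reagents that add atoms: tert-butyldimethylsilyl chloride, CC(C)(C)[Si](C)(C)Cl
Why: Standard silylation of the primary alcohol, so that only the ketone enolate is acylated in step 8.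

Step 8
Reactants: 10 4-[(tert-butyldimethylsilyl)oxy]butan-2-one; 11 (E)-but-2-enoyl chloride
Product: 13 (E)-1-[(tert-butyldimethylsilyl)oxy]oct-6-ene-3,5-dione, via lithium enolate 12 (not isolated)
Conditions: 10 (2.0 equiv), LiN(SiMe3)2 (2.0 equiv), THF, −78 °C; then 11 (1.0 equiv), −78 to 0 °C
Reagents that add atoms: none
Why: Crossed Claisen condensation, with kinetic deprotonation at the methyl group and C-acylation by the acid chloride, the second equivalent of enolate deprotonating the β-diketone as it forms.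

Step 9
Reactants: 13 (E)-1-[(tert-butyldimethylsilyl)oxy]oct-6-ene-3,5-dione
Product: 15 6-[(1E)-prop-1-en-1-yl]-2,3-dihydro-4H-pyran-4-one, via hydroxy diketone 14 (not isolated)
Conditions: TsOH·H2O (0.2 equiv), MeOH, 23 °C; then toluene, 60 °C
Reagents that add atoms: none
Why: Acidic desilylation, then 6-exo-trig hemiketalisation of the primary alcohol onto the enone carbonyl and dehydration (cyclodehydration of a δ-hydroxy β-diketone) should close ring A as a vinylogous ester.

Step 10
Reactants: 15 6-[(1E)-prop-1-en-1-yl]-2,3-dihydro-4H-pyran-4-one; 8 1-(1H-benzotriazol-1-yl)-1-oxopropan-2-yl 2-methoxy-4-(methoxymethoxy)-6-methylbenzoate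
Product: 17 1-oxo-1-{4-oxo-6-[(1E)-prop-1-en-1-yl]-3,4-dihydro-2H-pyran-3-yl}propan-2-yl 2-methoxy-4-(methoxymethoxy)-6-methylbenzoate, via lithium enolate 16 (not isolated)
Conditions: 15 (2.2 equiv), LiN(SiMe3)2 (2.1 equiv), THF, −78 °C; then 8 (1.0 equiv), −78 to −40 °C; aq. NH4Cl
Reagents that add atoms: none
Why: Kinetic α′-deprotonation of the vinylogous ester at the ring CH2 and Claisen-type C-acylation of the lithium enolate by the N-acylbenzotriazole should give the β-diketone, the hindered aryl ester being untouched.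

Step 11
Reactants: 17 1-oxo-1-{4-oxo-6-[(1E)-prop-1-en-1-yl]-3,4-dihydro-2H-pyran-3-yl}propan-2-yl 2-methoxy-4-(methoxymethoxy)-6-methylbenzoate
Product: 18 1-oxo-1-{6-[(1E)-prop-1-en-1-yl]-4-[(trifluoromethanesulfonyl)oxy]-2H-pyran-3-yl}propan-2-yl 2-methoxy-4-(methoxymethoxy)-6-methylbenzoate
Conditions: Tf2O, i-Pr2NEt, CH2Cl2, −78 °C
Reagents that add atoms: trifluoromethanesulfonic anhydride, O=S(=O)(OS(=O)(=O)C(F)(F)F)C(F)(F)F
Why: Enol triflate formation from the β-diketone should take place at the ring oxygen, as with 2-acylcycloalkanones, because it is the less hindered and (through donation from the ring oxygen) the more electron-rich terminus, giving the fully conjugated 2H-pyranyl triflate.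

Step 12
Reactants: 18 1-oxo-1-{6-[(1E)-prop-1-en-1-yl]-4-[(trifluoromethanesulfonyl)oxy]-2H-pyran-3-yl}propan-2-yl 2-methoxy-4-(methoxymethoxy)-6-methylbenzoate; 19 2-[(E)-2-ethoxyethenyl]-4,4,5,5-tetramethyl-1,3,2-dioxaborolane
Product: 20 1-{4-[(E)-2-ethoxyethenyl]-6-[(1E)-prop-1-en-1-yl]-2H-pyran-3-yl}-1-oxopropan-2-yl 2-methoxy-4-(methoxymethoxy)-6-methylbenzoate
Conditions: Pd(PPh3)4 (5 mol%), K3PO4, 1,4-dioxane/H2O (10:1), 60 °C
Reagents that add atoms: none
Why: Suzuki–Miyaura coupling of the activated vinylogous acyl triflate with the alkenylboronate installs the masked acetaldehyde arm at C4a with retention of alkene geometry.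

Step 13
Reactants: 20 1-{4-[(E)-2-ethoxyethenyl]-6-[(1E)-prop-1-en-1-yl]-2H-pyran-3-yl}-1-oxopropan-2-yl 2-methoxy-4-(methoxymethoxy)-6-methylbenzoate
Product: 21 1-oxo-1-{4-(2-oxoethyl)-6-[(1E)-prop-1-en-1-yl]-2H-pyran-3-yl}propan-2-yl 2-methoxy-4-(methoxymethoxy)-6-methylbenzoate
Conditions: 1 M HCl/THF (1:4), 0 °C
Reagents that add atoms: water, O
Why: Enol ether hydrolysis (C-protonation, hydration of the oxocarbenium ion, loss of ethanol) in cold dilute acid should release the aldehyde while the MOM ether and the vinylogous ester of ring A survive.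

Step 14
Reactants: 21 1-oxo-1-{4-(2-oxoethyl)-6-[(1E)-prop-1-en-1-yl]-2H-pyran-3-yl}propan-2-yl 2-methoxy-4-(methoxymethoxy)-6-methylbenzoate
Product: 23 (6R,7R)-6-hydroxy-7-methyl-8-oxo-3-[(1E)-prop-1-en-1-yl]-5,6,7,8-tetrahydro-1H-isochromen-7-yl 2-methoxy-4-(methoxymethoxy)-6-methylbenzoate, via tetrasubstituted enol 22 (not isolated)
Conditions: the appropriate enantiomer of TRIP [3,3′-bis(2,4,6-triisopropylphenyl)-1,1′-binaphthyl-2,2′-diyl hydrogen phosphate] (10 mol%), toluene (0.02 M), 4 Å molecular sieves, 40 °C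
Reagents that add atoms: none
Why: Proposed new method: the chiral phosphoric acid should enolise the C8 ketone of 21 toward C7, its only α-CH and one that the acyloxy group acidifies, to the hydrogen-bonded (Z)-enol 22, and then hold the enol OH (at P=O) and the aldehyde C=O (at P–OH) together so that C7 adds to C6; the closest known reaction types are the chiral-phosphoric-acid-catalysed intramolecular 6-(enolendo) aldolisation of triketones and phosphoric-acid enol catalysis, which turns racemic α-branched ketones into quaternary stereocentres by Michael addition or amination. Ring B closes in the 6-(enolendo)-exo-trig mode, the tether being the rigid cis C8–C8a=C4a–C5 unit of ring A. C7 is set by the catalyst, which selects one face of the achiral enol, so that both enantiomers of 21 should converge on 7R; C6 is set relative to C7 in the bridged transition state, where the aldehyde oxygen must lie pseudo-axial to reach the phosphate that also binds the enol OH and so ends up cis to the pseudo-equatorial acyloxy group (6R). The step needs enolisation toward C7 to be productive in the presence of the more acidic C5 hydrogens and needs the ester to stay on O7: enolisation at C5 only shuttles 21 between tautomers that feed the same manifold, the 2,6-disubstituted benzoate is too hindered to migrate to the new hydroxyl, and the quaternary C7 of 23 can neither epimerise nor dehydrate.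

Step 15
Reactants: 23 (6R,7R)-6-hydroxy-7-methyl-8-oxo-3-[(1E)-prop-1-en-1-yl]-5,6,7,8-tetrahydro-1H-isochromen-7-yl 2-methoxy-4-(methoxymethoxy)-6-methylbenzoate
Product: 24 (6R,7R)-6-hydroxy-7-methyl-8-oxo-3-[(1E)-prop-1-en-1-yl]-5,6,7,8-tetrahydro-1H-isochromen-7-yl 4-hydroxy-2-methoxy-6-methylbenzoate
Conditions: CF3CO2H/CH2Cl2 (1:10), 0 °C; aq. NaHCO3
Reagents that add atoms: none
Why: Acidolysis of the aryl MOM acetal; the tertiary benzoate, the β-hydroxy ketone (no hydrogen at C7) and the vinylogous ester of ring A should tolerate brief cold acid, and no stereocentre is touched.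

**Compound list**
1 | methyl 2,4-dihydroxy-6-methylbenzoate (methyl orsellinate) | COC(=O)c1c(C)cc(O)cc1O | starting material
2 | methyl 2-hydroxy-4-(methoxymethoxy)-6-methylbenzoate | COC(=O)c1c(C)cc(OCOC)cc1O | intermediate
3 | methyl 2-methoxy-4-(methoxymethoxy)-6-methylbenzoate | COC(=O)c1c(C)cc(OCOC)cc1OC | intermediate
4 | 2-methoxy-4-(methoxymethoxy)-6-methylbenzoic acid | OC(=O)c1c(C)cc(OCOC)cc1OC | intermediate
5 | benzyl 2-bromopropanoate (racemic) | CC(Br)C(=O)OCc1ccccc1 | starting material
6 | benzyl 2-{[2-methoxy-4-(methoxymethoxy)-6-methylbenzoyl]oxy}propanoate (racemic) | CC(OC(=O)c1c(C)cc(OCOC)cc1OC)C(=O)OCc1ccccc1 | intermediate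
7 | 2-{[2-methoxy-4-(methoxymethoxy)-6-methylbenzoyl]oxy}propanoic acid (racemic) | CC(OC(=O)c1c(C)cc(OCOC)cc1OC)C(O)=O | intermediate
8 | 1-(1H-benzotriazol-1-yl)-1-oxopropan-2-yl 2-methoxy-4-(methoxymethoxy)-6-methylbenzoate (racemic) | CC(OC(=O)c1c(C)cc(OCOC)cc1OC)C(=O)n1nnc2ccccc12 | intermediate
9 | 4-hydroxybutan-2-one | CC(=O)CCO | starting material
10 | 4-[(tert-butyldimethylsilyl)oxy]butan-2-one | CC(=O)CCO[Si](C)(C)C(C)(C)C | intermediate
11 | (E)-but-2-enoyl chloride | C/C=C/C(Cl)=O | starting material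
12 | lithium 4-[(tert-butyldimethylsilyl)oxy]but-1-en-2-olate | [Li+].[O-]C(=C)CCO[Si](C)(C)C(C)(C)C | intermediate (not isolated)
13 | (E)-1-[(tert-butyldimethylsilyl)oxy]oct-6-ene-3,5-dione | C/C=C/C(=O)CC(=O)CCO[Si](C)(C)C(C)(C)C | intermediate
14 | (E)-1-hydroxyoct-6-ene-3,5-dione | C/C=C/C(=O)CC(=O)CCO | intermediate (not isolated)
15 | 6-[(1E)-prop-1-en-1-yl]-2,3-dihydro-4H-pyran-4-one | C/C=C/C1=CC(=O)CCO1 | intermediate
16 | lithium 6-[(1E)-prop-1-en-1-yl]-2H-pyran-4-olate | [Li+].[O-]C1=CCOC(/C=C/C)=C1 | intermediate (not isolated)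
17 | 1-oxo-1-{4-oxo-6-[(1E)-prop-1-en-1-yl]-3,4-dihydro-2H-pyran-3-yl}propan-2-yl 2-methoxy-4-(methoxymethoxy)-6-methylbenzoate (stereoisomer and enol mixture) | C/C=C/C1=CC(=O)C(CO1)C(=O)C(C)OC(=O)c1c(C)cc(OCOC)cc1OC | intermediate
18 | 1-oxo-1-{6-[(1E)-prop-1-en-1-yl]-4-[(trifluoromethanesulfonyl)oxy]-2H-pyran-3-yl}propan-2-yl 2-methoxy-4-(methoxymethoxy)-6-methylbenzoate (racemic) | C/C=C/C1=CC(OS(=O)(=O)C(F)(F)F)=C(CO1)C(=O)C(C)OC(=O)c1c(C)cc(OCOC)cc1OC | intermediate
19 | 2-[(E)-2-ethoxyethenyl]-4,4,5,5-tetramethyl-1,3,2-dioxaborolane | CCO/C=C/B1OC(C)(C)C(C)(C)O1 | starting material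
20 | 1-{4-[(E)-2-ethoxyethenyl]-6-[(1E)-prop-1-en-1-yl]-2H-pyran-3-yl}-1-oxopropan-2-yl 2-methoxy-4-(methoxymethoxy)-6-methylbenzoate (racemic) | C/C=C/C1=CC(/C=C/OCC)=C(CO1)C(=O)C(C)OC(=O)c1c(C)cc(OCOC)cc1OC | intermediate
21 | 1-oxo-1-{4-(2-oxoethyl)-6-[(1E)-prop-1-en-1-yl]-2H-pyran-3-yl}propan-2-yl 2-methoxy-4-(methoxymethoxy)-6-methylbenzoate (racemic) | C/C=C/C1=CC(CC=O)=C(CO1)C(=O)C(C)OC(=O)c1c(C)cc(OCOC)cc1OC | intermediate
22 | (Z)-1-hydroxy-1-{4-(2-oxoethyl)-6-[(1E)-prop-1-en-1-yl]-2H-pyran-3-yl}prop-1-en-2-yl 2-methoxy-4-(methoxymethoxy)-6-methylbenzoate | C/C=C/C1=CC(CC=O)=C(CO1)/C(O)=C(\C)OC(=O)c1c(C)cc(OCOC)cc1OC | intermediate (not isolated)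
23 | (6R,7R)-6-hydroxy-7-methyl-8-oxo-3-[(1E)-prop-1-en-1-yl]-5,6,7,8-tetrahydro-1H-isochromen-7-yl 2-methoxy-4-(methoxymethoxy)-6-methylbenzoate | C/C=C/C1=CC2=C(CO1)C(=O)[C@](C)(OC(=O)c1c(C)cc(OCOC)cc1OC)[C@H](O)C2 | intermediate
24 | (6R,7R)-6-hydroxy-7-methyl-8-oxo-3-[(1E)-prop-1-en-1-yl]-5,6,7,8-tetrahydro-1H-isochromen-7-yl 4-hydroxy-2-methoxy-6-methylbenzoate | C/C=C/C1=CC2=C(CO1)C(=O)[C@](C)(OC(=O)c1c(C)cc(O)cc1OC)[C@H](O)C2 | target

**Totals**
Total step count: 15. Longest linear sequence: 12 steps (steps 1–6 and 10–15, from methyl orsellinate).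

**Three steps most likely to fail**

Step 14 (key step, proposed new method). Enolisation toward C7 may be slower than drift of the 2-oxoethyl arm into conjugation, and the catalyst may not discriminate the two enol faces or the two aldehyde orientations well enough; the sense of induction of TRIP would have to be established and its enantiomer chosen so that (6R,7R)-23 is formed. Fallback with known chemistry (a chiral acetal template instead of a chiral catalyst), setting out from 20 and rejoining at 23: acid-catalysed transacetalisation of the enol ether of 20 with (2R,4R)-pentane-2,4-diol (PPTS, CH2Cl2, 23 °C) should give the dioxane acetal F1. Me3SiOTf/i-Pr2NEt (CH2Cl2, −78 °C) should convert the ketone into its enol silane at C7 and ionise the acetal. The intramolecular Mukaiyama-type acetal aldol, with SN2-like opening of the C–O bond next to the axial methyl group (inversion, expected to give 6R) and the racemic C7–H centre again erased, should give after aqueous work-up the ring-closed hydroxy ether F2. Dess–Martin oxidation (NaHCO3, CH2Cl2) should give the β-alkoxy ketone F3, and β-elimination with dibenzylammonium trifluoroacetate (benzene, 50 °C) should expel pent-3-en-2-one and deliver 23.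

Step 13. Acid may move the β,γ-double bond of the new aldehyde into conjugation or start an uncatalysed, racemic ring closure during hydrolysis. Fallback that avoids acid, setting out from 18 and rejoining at 21: Negishi coupling of 18 with HC≡CZnBr (from HC≡CMgBr and ZnBr2; Pd(PPh3)4, THF, 23 °C) should give the terminal enyne F4. Ruthenium-catalysed anti-Markovnikov hydration through a vinylidene complex (CpRu(MeCN)3PF6, 5,5′-bis(trifluoromethyl)-2,2′-bipyridine, N-methylpyrrolidone/H2O, 25 °C) should then give 21 under neutral conditions.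

Step 10. O-acylation of the enolate, or proton transfer from the acidic α-CH of the acyl donor, may compete with C-acylation. Fallback by aldol addition and oxidation, setting out from 7 and 15 and rejoining at 17: BH3·THF reduction of acid 7 should give the primary alcohol F5 and Dess–Martin oxidation the aldehyde F6. Aldol addition of lithium enolate 16 (from 15 and LiN(SiMe3)2) to F6 (THF, −78 °C) should give the β-hydroxy ketone F7, and Dess–Martin oxidation of F7 should give 17.

**Further compounds**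
F1 | step 14 | 1-{4-{[(4R,6R)-4,6-dimethyl-1,3-dioxan-2-yl]methyl}-6-[(1E)-prop-1-en-1-yl]-2H-pyran-3-yl}-1-oxopropan-2-yl 2-methoxy-4-(methoxymethoxy)-6-methylbenzoate | C/C=C/C1=CC(CC2O[C@H](C)C[C@@H](C)O2)=C(CO1)C(=O)C(C)OC(=O)c1c(C)cc(OCOC)cc1OC
F2 | step 14 | (6R,7R)-6-{[(2R,4R)-4-hydroxypentan-2-yl]oxy}-7-methyl-8-oxo-3-[(1E)-prop-1-en-1-yl]-5,6,7,8-tetrahydro-1H-isochromen-7-yl 2-methoxy-4-(methoxymethoxy)-6-methylbenzoate | C/C=C/C1=CC2=C(CO1)C(=O)[C@](C)(OC(=O)c1c(C)cc(OCOC)cc1OC)[C@H](O[C@H](C)C[C@@H](C)O)C2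
F3 | step 14 | (6R,7R)-7-methyl-8-oxo-6-{[(2R)-4-oxopentan-2-yl]oxy}-3-[(1E)-prop-1-en-1-yl]-5,6,7,8-tetrahydro-1H-isochromen-7-yl 2-methoxy-4-(methoxymethoxy)-6-methylbenzoate | C/C=C/C1=CC2=C(CO1)C(=O)[C@](C)(OC(=O)c1c(C)cc(OCOC)cc1OC)[C@H](O[C@H](C)CC(C)=O)C2
F4 | step 13 | 1-{4-ethynyl-6-[(1E)-prop-1-en-1-yl]-2H-pyran-3-yl}-1-oxopropan-2-yl 2-methoxy-4-(methoxymethoxy)-6-methylbenzoate | C/C=C/C1=CC(C#C)=C(CO1)C(=O)C(C)OC(=O)c1c(C)cc(OCOC)cc1OC
F5 | step 10 | 1-hydroxypropan-2-yl 2-methoxy-4-(methoxymethoxy)-6-methylbenzoate | CC(CO)OC(=O)c1c(C)cc(OCOC)cc1OC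
F6 | step 10 | 1-oxopropan-2-yl 2-methoxy-4-(methoxymethoxy)-6-methylbenzoate | CC(C=O)OC(=O)c1c(C)cc(OCOC)cc1OC
F7 | step 10 | 1-hydroxy-1-{4-oxo-6-[(1E)-prop-1-en-1-yl]-3,4-dihydro-2H-pyran-3-yl}propan-2-yl 2-methoxy-4-(methoxymethoxy)-6-methylbenzoate | C/C=C/C1=CC(=O)C(CO1)C(O)C(C)OC(=O)c1c(C)cc(OCOC)cc1OC
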